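## Structural features

The target is a 1-aryl-1,2-dihydronaphthalene lignan. Benzo ring A (C4a, C5–C8, C8a) is fused to the partly saturated ring B (C1–C4), and a 4-hydroxy-3-methoxyphenyl ring E is attached at C1. Ring A carries hydrogen at C5 and C8, methoxyl at C6 and a free hydroxyl at C7. Ring B carries the C3=C4 double bond, conjugated with both ring A and the C3 formyl group, and an acetoxymethyl group on C2. The only stereocentres, C1 (S, benzylic to rings A and E) and C2 (R), are adjacent and hold aryl and acetoxymethyl trans. The fragile groups are the enal, the primary acetate (hydrolysis, migration, base-induced loss through C2–H), the two phenols and the 1,2-dihydronaphthalene, which aromatises on oxidation with loss of both stereocentres. The real difficulty is control of C1 and C2, in the relative and the absolute sense, next to an unsaturated, oxidation-prone ring, while the 6-methoxy/7-hydroxy pattern of ring A is kept distinct from the same pair on ring E. The key step exploits the fact that C6, C7, C8 and C8a of ring A map onto C3, C4, C5 and C6 of a 3-methoxy-4-silyloxy-2-pyrone, and C4a and C5 onto a terminal alkyne. The chain C1–C2–C3=C4 that joins them becomes ring B, so both stereocentres, the acetate and the enal are in place before either ring exists.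

## Logic of the disconnections

28 from 27: the two aryl O–Si bonds are cut. Both phenols stay masked by one kind of group throughout, and its removal needs only buffered fluoride, which the acetate, the enal and the dihydronaphthalene tolerate. The demand on the forward step is a near-neutral medium.

27 from 25 (through 26): C5–C6 and C4a–C8a are cut and CO2 is put back across C6 and C8a. Two rings and the whole substitution pattern of ring A reduce to a monocyclic pyrone and an acyclic enyne tether, and no stereocentre is touched. The forward step needs a terminal alkyne, the C3=C4 geometry with C2 and alkynyl cis, and a substrate that survives heating. The pyrone oxygen is a vinylogous silyl ester, so 25 carries triisopropylsilyl groups; a tert-butyldimethylsilyl group at that position would be too easily lost in the four steps that follow its introduction.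

25 from 24, and 24 from 21 and 22: the C(sp)–Si bond and then the C3=C4 double bond are cut. The enynal is the most sensitive part of 25 and is therefore made last. An aldol condensation gives the thermodynamic E enal, which is exactly the geometry the cycloaddition needs. The silyl cap of 22 protects the ynal against conjugate addition and polymerisation. The forward steps must be mild enough for the silyl pyrone and for C1–H.

21 from 20, and 20 from 18: these are changes of oxidation state at the terminal carbon of a vinyl group. The vinyl group is inert through the construction of the pyrone and is the direct outcome of a [3,3] rearrangement. The forward steps need a hydroboration that ignores the pyrone and an oxidative work-up that spares the pyrone silyl ether.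

18 from 17, 17 from 16, and 16 from 9 and 14: the pyrone O–Si bond, the lactone C–O bond and then the C–C bond between the carboxyl carbon of 9 and the terminal carbon of 14 are cut. The heterocycle reduces to a carboxylic acid and a four-carbon unit whose constitution already fixes which oxygen of the future ring A is methylated. C1 is benzylic and alpha to the acyl group at this stage, so the C–C bond must be formed without base; this is why 14 is a silyl dienol ether and not a dianion.

14 from 12, and 12 from 10: two O–Si bonds and one C–C bond are cut, which leads back to a commercial ester and an acetyl donor.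

9 from 7: the C1–C2 bond is cut and the allylic C–O bond of an ester is restored. Both stereocentres then arise together in one chair transition state from two alkene geometries. Arylacetates give the ketene acetal with aryl cis to the metal-bearing oxygen, which puts the aryl group equatorial; the 2,3-syn acid (trans on ring B) therefore requires the E allylic ester. The Z isomer of 7 would place the acetoxymethyl group axial and give the 2,3-anti acid, that is the cis relationship on ring B, so it is not used. The absolute sense must come from a chiral controller on the enolate oxygen. The acetate of 7 is carried from here to 28, so no later step may use a strong base or nucleophile.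

7 from 3 and 5, 3 from 1, and 5 from 4: one ester C–O bond, one O–Si bond and one acetyl C–O bond are cut. These lead to three commercial materials, with the alkene geometry bought in 4.

## Other disconnections considered

Alternative 1: The cuts are C1–aryl and C2–C3. In the forward step a chiral complex of monovalent rhodium would transfer the aryl group of boronic acid A2 to the beta carbon of cinnamate A1, and the resulting enolate would close ring B by aldol addition to the side-chain ketone, giving tetralin A3. In its favour, the step is convergent, ring E enters late from a robust reagent, and a catalytic amount of chiral ligand sets C1 and relays it to C2 through a closed aldol transition state. On absolute stereocontrol it is the better plan, because the chosen route needs a stoichiometric, though recoverable, controller. Against it, an ortho-substituted cinnamate ester is a slow acceptor, and protodeboronation and enolisation of the benzylic ketone in A1 would compete. A3 is also still far from 28: the tertiary alcohol must be eliminated toward C4 and not toward C2, the ester must be reduced and acetylated, and the acetal must be opened. In the chosen plan the key step delivers ring B with formyl, alkene and acetate already correct. On convergence the two plans are equal; on steps after the key step the alternative is worse.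

Alternative 2: The cuts are C3–C4 and C4–C4a, that is removal of C4 from ring B. In the forward step a Lewis acid would promote addition of trimethylsilyldiazomethane A5 to the carbonyl group of trans-indanone A4, and migration of the ring A carbon, followed by protodesilylation, would give the 2-tetralone A6. In its favour, the trans arrangement in A4 is the thermodynamic one in a rigid five-membered ring and could be corrected by equilibration. On security of the relative configuration at C1 and C2 it is therefore the equal or the better of the chosen plan, which relies on kinetic control in a chair transition state. Against it, migration of the electron-rich aryl carbon must beat migration of the secondary alkyl carbon C2, and A6 is a beta-silyloxy ketone that can eliminate or epimerise at C2. The C3 ketone must then be turned into the formyl-bearing alkene (regioselective enol sulfonate toward C4, then a palladium-catalysed formylation) and the primary silyl ether exchanged for acetate. Ring A must also be bought or made with its full substitution, whereas the chosen plan builds it with the pattern fixed by constitution. Step economy is similar or worse.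

Alternative 3: The cuts are C1–C2 and C3–C4. In the forward step irradiation of benzaldehyde A7 in the presence of enal A8 should give tetralin A9 by photoenolisation and [4+2] addition. In its favour, ring B arrives with every carbon in the right oxidation state, and only dehydration of the beta-hydroxy aldehyde and desilylation remain. On step economy this is clearly the better plan. The E geometry of A8 should also translate into the trans relationship of formyl and acetoxymethyl. Against it, there is no inherent absolute control, so a chiral Lewis acid of limited precedent for enal dienophiles, or a resolution, would be needed. The configuration at C1 depends on the geometry of the aryl-bearing terminus of the photoenol, which is less certain than a chair [3,3] transition state. A8 and the products are also light- and base-sensitive. On ring A regiochemistry the two plans are equal, since ring A is preformed here and tether-controlled in the chosen plan.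

Key step: step 14

Assumption: the diazaborolidine controller is taken to give useful induction with an arylacetate; its enantiomer is chosen so that the (2S,3S) acid 9 is formed.

Step 1
Reactants: 1 homovanillic acid
Product: 3 2-[3-methoxy-4-(triisopropylsilyloxy)phenyl]acetic acid, via bis-silyl ester 2 (not isolated)
Conditions: iPr3SiCl (2.3 equiv), imidazole, DMF, rt; then K2CO3, THF–MeOH–H2O, 0 °C; citric acid work-up
Reagents that add atoms: triisopropylsilyl chloride, CC(C)[Si](Cl)(C(C)C)C(C)C
Why: Both acidic groups are silylated, and the silyl ester is far more labile than the hindered aryl silyl ether, so brief carbonate hydrolysis should free only the carboxylic acid (silylation, then selective silyl ester hydrolysis).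

Step 2
Reactants: 4 (E)-but-2-ene-1,4-diol
Product: 5 (E)-4-hydroxybut-2-en-1-yl acetate
Conditions: Ac2O (0.3 equiv relative to 4), Et3N, DMAP (cat.), THF, 0 °C
Reagents that add atoms: acetic anhydride, CC(=O)OC(C)=O
Why: Acylation with the cheap diol in excess favours the monoacetate, which is separated from unchanged diol by extraction and chromatography; the alkene geometry is not touched (nucleophilic acyl substitution).

Step 3
Reactants: 3 2-[3-methoxy-4-(triisopropylsilyloxy)phenyl]acetic acid; 5 (E)-4-hydroxybut-2-en-1-yl acetate
Product: 7 (E)-4-acetoxybut-2-en-1-yl 2-[3-methoxy-4-(triisopropylsilyloxy)phenyl]acetate, via O-acylisourea 6 (not isolated)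
Conditions: EDC·HCl, DMAP (cat.), CH2Cl2, 0 °C → rt
Reagents that add atoms: none
Why: Carbodiimide activation joins an unhindered arylacetic acid to a primary allylic alcohol under neutral conditions that leave the acetate and the aryl silyl ether alone (Steglich-type esterification).

Step 4
Reactants: 7 (E)-4-acetoxybut-2-en-1-yl 2-[3-methoxy-4-(triisopropylsilyloxy)phenyl]acetate
Product: 9 (2S,3S)-3-(acetoxymethyl)-2-[3-methoxy-4-(triisopropylsilyloxy)phenyl]pent-4-enoic acid, via boron ketene acetal 8 (not isolated)
Conditions: bis-sulfonamide (the enantiomer that delivers (2S,3S)-9) + BBr3, CH2Cl2, then removal of volatiles; 7, iPr2NEt, CH2Cl2, −78 °C, then 4 °C → rt; aqueous work-up at pH 3, controller recovered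
Reagents that add atoms: none
Why: Soft enolisation by the chiral bromoborane and the amine should give the O-boron ketene acetal with aryl cis to the boron-bearing oxygen, and the arylacetate is enolised in preference to the far less acidic acetate. The chair [3,3] shift (enantioselective ester enolate Claisen rearrangement of Ireland–Claisen type) with aryl and acetoxymethyl both equatorial gives the 2,3-syn acid, and the C2-symmetric diazaborolidine decides which face of the ketene acetal meets the allyl terminus, which sets both centres as (2S,3S).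

Step 5
Reactants: 10 methyl methoxyacetate
Product: 12 methyl 2-methoxy-3-oxobutanoate, via lithium enolate 11 (not isolated)
Conditions: LiN(iPr)2 (2.1 equiv), THF, −78 °C; AcCl; aqueous HCl work-up
Reagents that add atoms: acetyl chloride, CC(Cl)=O
Why: C-Acylation of the ester enolate (crossed Claisen condensation); the second equivalent of base converts the more acidic beta-keto ester into its enolate and so prevents a second acylation.

Step 6
Reactants: 12 methyl 2-methoxy-3-oxobutanoate
Product: 14 1,2-dimethoxy-1,3-bis(trimethylsilyloxy)buta-1,3-diene, via monosilyl enol ether 13 (not isolated)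
Conditions: Me3SiOTf (2.2 equiv), Et3N (2.5 equiv), Et2O, 0 °C → rt; filtration under argon, used crude
Reagents that add atoms: trimethylsilyl trifluoromethanesulfonate, C[Si](C)(C)OS(=O)(=O)C(F)(F)F
Why: Silyl triflate and amine convert a beta-keto ester first into the 3-silyloxy enoate and then, by O-silylation of the ester carbonyl and loss of a gamma proton, into the 1,3-bis(silyloxy)diene (double silyl enol ether formation).

Step 7
Reactants: 9 (2S,3S)-3-(acetoxymethyl)-2-[3-methoxy-4-(triisopropylsilyloxy)phenyl]pent-4-enoic acid; 14 1,2-dimethoxy-1,3-bis(trimethylsilyloxy)buta-1,3-diene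
Product: 16 methyl (6S,7S)-7-(acetoxymethyl)-2-methoxy-6-[3-methoxy-4-(triisopropylsilyloxy)phenyl]-3,5-dioxonon-8-enoate, via acid chloride 15 (not isolated)
Conditions: (COCl)2, DMF (cat.), CH2Cl2, 0 °C → rt, evaporation; 14 (1.5 equiv), CH2Cl2, −78 → 20 °C; aqueous NaHCO3 then dilute HCl
Reagents that add atoms: none
Why: The terminal carbon of the electron-rich bis(silyloxy)diene is acylated by the acid chloride without any base (gamma-acylation of a 1,3-bis(silyl enol ether), a Mukaiyama-type reaction), so the benzylic stereocentre next to the acyl group never meets an enolising reagent. Hydrolytic work-up gives the 3,5-dioxo ester as a mixture of C2 epimers and enol forms, which is of no consequence.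

Step 8
Reactants: 16 methyl (6S,7S)-7-(acetoxymethyl)-2-methoxy-6-[3-methoxy-4-(triisopropylsilyloxy)phenyl]-3,5-dioxonon-8-enoate
Product: 17 (2S)-2-{(S)-(4-hydroxy-3-methoxy-2-oxo-2H-pyran-6-yl)[3-methoxy-4-(triisopropylsilyloxy)phenyl]methyl}but-3-en-1-yl acetate
Conditions: DBU (1.5 equiv), THF, 4 Å molecular sieves, rt; dilute HCl work-up
Reagents that add atoms: none
Why: The enolate oxygen of the C5 carbonyl lactonises onto the methyl ester and tautomerisation gives the 4-hydroxy-2-pyrone (cyclisation of a 3,5-dioxo ester). The diketone enolate formed first makes deprotonation of the benzylic C–H unfavourable, and the sieves take up methanol so that the acetate is not transesterified.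

Step 9
Reactants: 17 (2S)-2-{(S)-(4-hydroxy-3-methoxy-2-oxo-2H-pyran-6-yl)[3-methoxy-4-(triisopropylsilyloxy)phenyl]methyl}but-3-en-1-yl acetate
Product: 18 (2S)-2-{(S)-[3-methoxy-2-oxo-4-(triisopropylsilyloxy)-2H-pyran-6-yl][3-methoxy-4-(triisopropylsilyloxy)phenyl]methyl}but-3-en-1-yl acetate
Conditions: iPr3SiCl, imidazole, CH2Cl2, 0 °C → rt
Reagents that add atoms: triisopropylsilyl chloride, CC(C)[Si](Cl)(C(C)C)C(C)C
Why: O-Silylation of the acidic vinylogous carboxylic acid gives the 4-silyloxy-2-pyrone; the bulky triisopropylsilyl group is chosen because this oxygen behaves as a vinylogous silyl ester.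

Step 10
Reactants: 18 (2S)-2-{(S)-[3-methoxy-2-oxo-4-(triisopropylsilyloxy)-2H-pyran-6-yl][3-methoxy-4-(triisopropylsilyloxy)phenyl]methyl}but-3-en-1-yl acetate
Product: 20 (2S)-4-hydroxy-2-{(S)-[3-methoxy-2-oxo-4-(triisopropylsilyloxy)-2H-pyran-6-yl][3-methoxy-4-(triisopropylsilyloxy)phenyl]methyl}butyl acetate, via alkylborane 19 (not isolated)
Conditions: 9-BBN (1.3 equiv), THF, 0 °C → rt; H2O2, pH 7 phosphate buffer, 0 °C
Reagents that add atoms: hydrogen peroxide, OO
Why: 9-BBN adds to the monosubstituted alkene with anti-Markovnikov regiochemistry and should not touch the conjugated pyrone, the lactone or the acetate; buffered peroxide oxidises the C–B bond without cleaving the pyrone silyl ether (hydroboration–oxidation).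

Step 11
Reactants: 20 (2S)-4-hydroxy-2-{(S)-[3-methoxy-2-oxo-4-(triisopropylsilyloxy)-2H-pyran-6-yl][3-methoxy-4-(triisopropylsilyloxy)phenyl]methyl}butyl acetate
Product: 21 (2S)-2-{(S)-[3-methoxy-2-oxo-4-(triisopropylsilyloxy)-2H-pyran-6-yl][3-methoxy-4-(triisopropylsilyloxy)phenyl]methyl}-4-oxobutyl acetate
Conditions: Dess–Martin periodinane, NaHCO3, CH2Cl2, 0 °C → rt
Reagents that add atoms: none
Why: Dess–Martin oxidation under bicarbonate buffer stops at the aldehyde and is neutral enough for the silyl pyrone and for the stereocentre next to it.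

Step 12
Reactants: 21 (2S)-2-{(S)-[3-methoxy-2-oxo-4-(triisopropylsilyloxy)-2H-pyran-6-yl][3-methoxy-4-(triisopropylsilyloxy)phenyl]methyl}-4-oxobutyl acetate; 22 3-(trimethylsilyl)propynal
Product: 24 (2R,3E)-3-formyl-2-{(S)-[3-methoxy-2-oxo-4-(triisopropylsilyloxy)-2H-pyran-6-yl][3-methoxy-4-(triisopropylsilyloxy)phenyl]methyl}-6-(trimethylsilyl)hex-3-en-5-yn-1-yl acetate, via aldol adduct 23 (not isolated)
Conditions: 22 (1.5 equiv), pyrrolidine (20 mol%), PhCO2H (20 mol%), CH2Cl2, 4 Å molecular sieves, 0 °C → rt
Reagents that add atoms: none
Why: The amine forms an enamine at the only enolisable aldehyde, which adds to the non-enolisable ynal; amine-assisted dehydration then gives the alpha-substituted enal in its stable E geometry, with alkynyl trans to formyl and cis to C2 (secondary-amine-catalysed aldol condensation). The silyl cap hinders conjugate addition of the amine to the ynal.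

Step 13
Reactants: 24 (2R,3E)-3-formyl-2-{(S)-[3-methoxy-2-oxo-4-(triisopropylsilyloxy)-2H-pyran-6-yl][3-methoxy-4-(triisopropylsilyloxy)phenyl]methyl}-6-(trimethylsilyl)hex-3-en-5-yn-1-yl acetate
Product: 25 (2R,3E)-3-formyl-2-{(S)-[3-methoxy-2-oxo-4-(triisopropylsilyloxy)-2H-pyran-6-yl][3-methoxy-4-(triisopropylsilyloxy)phenyl]methyl}hex-3-en-5-yn-1-yl acetate
Conditions: AgNO3 (10 mol%), acetone–H2O–CH2Cl2, rt, dark; used at once
Reagents that add atoms: none
Why: Monovalent silver activates only the silylalkyne toward protodesilylation by water, so the aryl and pyrone silyl ethers, the acetate and the enal should remain (silver-catalysed C(sp)–Si cleavage).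

Step 14
Reactants: 25 (2R,3E)-3-formyl-2-{(S)-[3-methoxy-2-oxo-4-(triisopropylsilyloxy)-2H-pyran-6-yl][3-methoxy-4-(triisopropylsilyloxy)phenyl]methyl}hex-3-en-5-yn-1-yl acetate
Product: 27 [(1S,2R)-3-formyl-6-methoxy-1-[3-methoxy-4-(triisopropylsilyloxy)phenyl]-7-(triisopropylsilyloxy)-1,2-dihydronaphthalen-2-yl]methyl acetate, via bridged lactone 26 (not isolated)
Conditions: toluene (0.01 M), BHT (cat.), degassed, 120 °C, sealed tube
Reagents that add atoms: none
Why: The electron-rich 3-methoxy-4-silyloxy-2-pyrone reacts as a diene through its C3 and C6 with the alkyne, whose acceptor character is raised by conjugation through C3=C4 with the formyl group; a concerted, asynchronous [4+2] cycloaddition forms C4a–C8a and C5–C6 and gives the 2-oxabicyclo[2.2.2]octadienone 26. Retro-[4+2] loss of CO2 from 26 is driven by aromatisation and delivers ring A. The closest known reaction type is the intramolecular Diels–Alder reaction of 2-pyrones with tethered alkynes followed by extrusion of CO2. Ring A closes by cycloaddition–cycloreversion; ring B closes in the cycloaddition itself, as the six-membered ring defined by the four-atom tether C1–C2–C3=C4 between pyrone C6 and the internal alkyne carbon. No stereocentre is created in 27: the bridgehead centres of 26 disappear with CO2, so either face of the pyrone may react, and C1 and C2 pass through unchanged under neutral thermal conditions. The regiochemistry (methoxyl at C6, silyloxy at C7) is enforced by the tether, which lets only the internal alkyne carbon reach pyrone C6. The reactive geometry, C2 and alkynyl cis on C3=C4, is the one set in step 12; high dilution, exclusion of oxygen and a radical inhibitor are meant to suppress polymerisation of the enynal and dehydrogenation of the product.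

Step 15
Reactants: 27 [(1S,2R)-3-formyl-6-methoxy-1-[3-methoxy-4-(triisopropylsilyloxy)phenyl]-7-(triisopropylsilyloxy)-1,2-dihydronaphthalen-2-yl]methyl acetate
Product: 28 [(1S,2R)-3-formyl-7-hydroxy-1-(4-hydroxy-3-methoxyphenyl)-6-methoxy-1,2-dihydronaphthalen-2-yl]methyl acetate
Conditions: Bu4NF (2.4 equiv), AcOH (3 equiv), THF, 0 °C
Reagents that add atoms: none
Why: Fluoride cleaves both aryl O–Si bonds, and acetic acid protonates the phenoxides as they form, so the acetate and the enal are not exposed to base (buffered fluoride desilylation).

Compound list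

1 | homovanillic acid, 2-(4-hydroxy-3-methoxyphenyl)acetic acid | COc1cc(CC(=O)O)ccc1O | starting material
2 | triisopropylsilyl 2-[3-methoxy-4-(triisopropylsilyloxy)phenyl]acetate (not isolated) | COc1cc(CC(=O)O[Si](C(C)C)(C(C)C)C(C)C)ccc1O[Si](C(C)C)(C(C)C)C(C)C | intermediate
3 | 2-[3-methoxy-4-(triisopropylsilyloxy)phenyl]acetic acid | COc1cc(CC(=O)O)ccc1O[Si](C(C)C)(C(C)C)C(C)C | intermediate
4 | (E)-but-2-ene-1,4-diol | OC/C=C/CO | starting material
5 | (E)-4-hydroxybut-2-en-1-yl acetate | CC(=O)OC/C=C/CO | intermediate
6 | O-acylisourea from 3 and EDC (not isolated) | CCN=C(NCCCN(C)C)OC(=O)Cc1ccc(O[Si](C(C)C)(C(C)C)C(C)C)c(OC)c1 | intermediate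
7 | (E)-4-acetoxybut-2-en-1-yl 2-[3-methoxy-4-(triisopropylsilyloxy)phenyl]acetate | COc1cc(CC(=O)OC/C=C/COC(C)=O)ccc1O[Si](C(C)C)(C(C)C)C(C)C | intermediate
8 | O-boron ketene acetal of 7, aryl cis to the boron-bearing oxygen, boron held in the trans-1,3-bis{[3,5-bis(trifluoromethyl)phenyl]sulfonyl}-4,5-diphenyl-1,3,2-diazaborolidine (not isolated; controller drawn without its configuration) | COc1cc(/C=C(\OB2N(S(=O)(=O)c3cc(C(F)(F)F)cc(C(F)(F)F)c3)C(c3ccccc3)C(c3ccccc3)N2S(=O)(=O)c2cc(C(F)(F)F)cc(C(F)(F)F)c2)OC/C=C/COC(C)=O)ccc1O[Si](C(C)C)(C(C)C)C(C)C | intermediate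
9 | (2S,3S)-3-(acetoxymethyl)-2-[3-methoxy-4-(triisopropylsilyloxy)phenyl]pent-4-enoic acid | COc1cc([C@H]([C@@H](COC(C)=O)C=C)C(=O)O)ccc1O[Si](C(C)C)(C(C)C)C(C)C | intermediate
10 | methyl methoxyacetate | COCC(=O)OC | starting material
11 | lithium enolate of 10 (not isolated) | [Li]OC(OC)=COC | intermediate
12 | methyl 2-methoxy-3-oxobutanoate | COC(C(C)=O)C(=O)OC | intermediate
13 | methyl 2-methoxy-3-(trimethylsilyloxy)but-2-enoate (not isolated) | COC(=O)C(OC)=C(C)O[Si](C)(C)C | intermediate
14 | 1,2-dimethoxy-1,3-bis(trimethylsilyloxy)buta-1,3-diene | C=C(O[Si](C)(C)C)C(OC)=C(OC)O[Si](C)(C)C | intermediate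
15 | (2S,3S)-3-(acetoxymethyl)-2-[3-methoxy-4-(triisopropylsilyloxy)phenyl]pent-4-enoyl chloride (not isolated) | COc1cc([C@H]([C@@H](COC(C)=O)C=C)C(Cl)=O)ccc1O[Si](C(C)C)(C(C)C)C(C)C | intermediate
16 | methyl (6S,7S)-7-(acetoxymethyl)-2-methoxy-6-[3-methoxy-4-(triisopropylsilyloxy)phenyl]-3,5-dioxonon-8-enoate (C2 epimers and enol forms) | COc1cc([C@H]([C@@H](COC(C)=O)C=C)C(=O)CC(=O)C(OC)C(=O)OC)ccc1O[Si](C(C)C)(C(C)C)C(C)C | intermediate
17 | (2S)-2-{(S)-(4-hydroxy-3-methoxy-2-oxo-2H-pyran-6-yl)[3-methoxy-4-(triisopropylsilyloxy)phenyl]methyl}but-3-en-1-yl acetate | COc1cc([C@H]([C@@H](COC(C)=O)C=C)C2=CC(O)=C(OC)C(=O)O2)ccc1O[Si](C(C)C)(C(C)C)C(C)C | intermediate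
18 | (2S)-2-{(S)-[3-methoxy-2-oxo-4-(triisopropylsilyloxy)-2H-pyran-6-yl][3-methoxy-4-(triisopropylsilyloxy)phenyl]methyl}but-3-en-1-yl acetate | COc1cc([C@H]([C@@H](COC(C)=O)C=C)C2=CC(O[Si](C(C)C)(C(C)C)C(C)C)=C(OC)C(=O)O2)ccc1O[Si](C(C)C)(C(C)C)C(C)C | intermediate
19 | B-alkyl-9-borabicyclo[3.3.1]nonane from 18 (not isolated) | COc1cc([C@H]([C@@H](COC(C)=O)CCB2C3CCCC2CCC3)C2=CC(O[Si](C(C)C)(C(C)C)C(C)C)=C(OC)C(=O)O2)ccc1O[Si](C(C)C)(C(C)C)C(C)C | intermediate
20 | (2S)-4-hydroxy-2-{(S)-[3-methoxy-2-oxo-4-(triisopropylsilyloxy)-2H-pyran-6-yl][3-methoxy-4-(triisopropylsilyloxy)phenyl]methyl}butyl acetate | COc1cc([C@H]([C@@H](COC(C)=O)CCO)C2=CC(O[Si](C(C)C)(C(C)C)C(C)C)=C(OC)C(=O)O2)ccc1O[Si](C(C)C)(C(C)C)C(C)C | intermediate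
21 | (2S)-2-{(S)-[3-methoxy-2-oxo-4-(triisopropylsilyloxy)-2H-pyran-6-yl][3-methoxy-4-(triisopropylsilyloxy)phenyl]methyl}-4-oxobutyl acetate | COc1cc([C@H]([C@@H](COC(C)=O)CC=O)C2=CC(O[Si](C(C)C)(C(C)C)C(C)C)=C(OC)C(=O)O2)ccc1O[Si](C(C)C)(C(C)C)C(C)C | intermediate
22 | 3-(trimethylsilyl)propynal | C[Si](C)(C)C#CC=O | starting material
23 | beta-hydroxy aldehyde from 21 and 22, mixture at the two new centres (not isolated) | COc1cc([C@H]([C@@H](COC(C)=O)C(C=O)C(O)C#C[Si](C)(C)C)C2=CC(O[Si](C(C)C)(C(C)C)C(C)C)=C(OC)C(=O)O2)ccc1O[Si](C(C)C)(C(C)C)C(C)C | intermediate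
24 | (2R,3E)-3-formyl-2-{(S)-[3-methoxy-2-oxo-4-(triisopropylsilyloxy)-2H-pyran-6-yl][3-methoxy-4-(triisopropylsilyloxy)phenyl]methyl}-6-(trimethylsilyl)hex-3-en-5-yn-1-yl acetate | COc1cc([C@H]([C@@H](COC(C)=O)/C(C=O)=C\C#C[Si](C)(C)C)C2=CC(O[Si](C(C)C)(C(C)C)C(C)C)=C(OC)C(=O)O2)ccc1O[Si](C(C)C)(C(C)C)C(C)C | intermediate
25 | (2R,3E)-3-formyl-2-{(S)-[3-methoxy-2-oxo-4-(triisopropylsilyloxy)-2H-pyran-6-yl][3-methoxy-4-(triisopropylsilyloxy)phenyl]methyl}hex-3-en-5-yn-1-yl acetate | COc1cc([C@H]([C@@H](COC(C)=O)/C(C=O)=C\C#C)C2=CC(O[Si](C(C)C)(C(C)C)C(C)C)=C(OC)C(=O)O2)ccc1O[Si](C(C)C)(C(C)C)C(C)C | intermediate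
26 | bridged lactone, the 2-oxabicyclo[2.2.2]octa-5,7-dien-3-one cycloadduct of 25, either bridgehead configuration (not isolated) | COc1cc([C@@H]2[C@@H](COC(C)=O)C(C=O)=CC3=CC4(OC)C(O[Si](C(C)C)(C(C)C)C(C)C)=CC23OC4=O)ccc1O[Si](C(C)C)(C(C)C)C(C)C | intermediate
27 | [(1S,2R)-3-formyl-6-methoxy-1-[3-methoxy-4-(triisopropylsilyloxy)phenyl]-7-(triisopropylsilyloxy)-1,2-dihydronaphthalen-2-yl]methyl acetate | COc1cc([C@H]2c3cc(O[Si](C(C)C)(C(C)C)C(C)C)c(OC)cc3C=C(C=O)[C@@H]2COC(C)=O)ccc1O[Si](C(C)C)(C(C)C)C(C)C | intermediate
28 | [(1S,2R)-3-formyl-7-hydroxy-1-(4-hydroxy-3-methoxyphenyl)-6-methoxy-1,2-dihydronaphthalen-2-yl]methyl acetate | COc1cc([C@H]2c3cc(O)c(OC)cc3C=C(C=O)[C@@H]2COC(C)=O)ccc1O | target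

Total step count: 15 steps; steps 2, 5 and 6 are side branches.
Longest linear sequence: 12 steps from 1 (steps 1, 3, 4 and 7 to 15).

Least certain steps

Step 14 (key step). The terminal enynal may oligomerise or decompose before it cyclises, because the alkyne is activated only vinylogously and the reaction needs prolonged heating. Fallback: set out from 24 and omit step 13. The capped alkyne is much less prone to polymerise and can be heated harder (o-dichlorobenzene, 150 °C). Cycloaddition would pass through the silylated bridged lactone F1 and, after loss of CO2, give the 5-trimethylsilyl dihydronaphthalene F2. The new aryl–silicon bond lies ortho to the C6 methoxyl, so ipso-protodesilylation with CF3CO2H in CH2Cl2 at 0 °C should remove it and return to the route at 27.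

Step 4. Facial selection by the controller, simple diastereoselection, or both may be poor for an arylacetate. The aryl-conjugated boron ketene acetal may also rearrange so slowly that warming erodes the selectivity. Fallback: from 7, enolise with KN(SiMe3)2 and Me3SiCl in toluene–THF at −78 °C. This should give the silyl ketene acetal F3 (aryl cis to the silyloxy group), which rearranges on warming to the racemic 2,3-syn acid F4 after hydrolytic work-up. Resolution by crystallisation of the 1-phenylethylammonium salt F5 (from the amine enantiomer that gives the less soluble salt with the wanted acid) and acidification returns to the route at 9.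

Step 7. Acylation of the diene by the hindered, doubly branched acid chloride may be slow. The acid chloride may also be lost on standing, through ketene formation or through attack of the acetate oxygen on the acyl chloride. Fallback: from 9, activate with carbonyldiimidazole to the acyl imidazolide F6 and add it at −78 °C to an excess of the dianion F7 of 12 (NaH, then n-BuLi, THF). This is the classical gamma-acylation of an acetoacetate dianion and returns to the route at 16. Its weakness is basicity, which is why it is not the first choice.

Step 12. The amine catalyst may be consumed by conjugate addition to the ynal or by attack at the pyrone silyl ether, or the reaction may stop at the aldol adduct. Fallback: from 21, form the tert-butyldimethylsilyl enol ether F8 (tBuMe2SiOTf, Et3N) and carry out a Mukaiyama aldol addition to 22 with BF3·OEt2 at −78 °C to reach 23 as an isolated compound. Mesylation (MsCl, Et3N, 0 °C) gives the mesylate F9, which eliminates under the same conditions and returns to the route at 24.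

Step 10. The pyrone silyl ether or the acetate may be lost during the oxidative work-up, or hydroboration of the hindered vinyl group may be incomplete. Fallback: from 18, an aldehyde-selective Wacker-type oxidation (PdCl2(PhCN)2, CuCl2, AgNO2, t-BuOH–MeNO2, O2) would convert the vinyl group directly into the aldehyde under non-basic conditions. It makes no new compound (F0), returns to the route at 21 and also bypasses step 11.

Further compounds

F1 | step 14 | trimethylsilyl-substituted bridged lactone from 24 (not isolated) | COc1cc([C@@H]2[C@@H](COC(C)=O)C(C=O)=CC3=C([Si](C)(C)C)C4(OC)C(O[Si](C(C)C)(C(C)C)C(C)C)=CC23OC4=O)ccc1O[Si](C(C)C)(C(C)C)C(C)C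
F2 | step 14 | [(1S,2R)-3-formyl-6-methoxy-1-[3-methoxy-4-(triisopropylsilyloxy)phenyl]-7-(triisopropylsilyloxy)-5-(trimethylsilyl)-1,2-dihydronaphthalen-2-yl]methyl acetate | COc1cc([C@H]2c3cc(O[Si](C(C)C)(C(C)C)C(C)C)c(OC)c([Si](C)(C)C)c3C=C(C=O)[C@@H]2COC(C)=O)ccc1O[Si](C(C)C)(C(C)C)C(C)C
F3 | step 4 | trimethylsilyl ketene acetal of 7, aryl cis to the silyloxy group | COc1cc(/C=C(\O[Si](C)(C)C)OC/C=C/COC(C)=O)ccc1O[Si](C(C)C)(C(C)C)C(C)C
F4 | step 4 | racemic (2S*,3S*)-3-(acetoxymethyl)-2-[3-methoxy-4-(triisopropylsilyloxy)phenyl]pent-4-enoic acid, both enantiomers | COc1cc([C@H]([C@@H](COC(C)=O)C=C)C(=O)O)ccc1O[Si](C(C)C)(C(C)C)C(C)C.COc1cc([C@@H]([C@H](COC(C)=O)C=C)C(=O)O)ccc1O[Si](C(C)C)(C(C)C)C(C)C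
F5 | step 4 | 1-phenylethylammonium salt of 9, amine drawn without its configuration | COc1cc([C@H]([C@@H](COC(C)=O)C=C)C(=O)[O-])ccc1O[Si](C(C)C)(C(C)C)C(C)C.CC([NH3+])c1ccccc1
F6 | step 7 | acyl imidazolide of 9 | COc1cc([C@H]([C@@H](COC(C)=O)C=C)C(=O)n2ccnc2)ccc1O[Si](C(C)C)(C(C)C)C(C)C
F7 | step 7 | sodium lithium dianion of 12 | C=C(O[Li])C(OC)=C(OC)O[Na]
F8 | step 12 | tert-butyldimethylsilyl enol ether of 21, either alkene geometry | COc1cc([C@H]([C@@H](COC(C)=O)C=CO[Si](C)(C)C(C)(C)C)C2=CC(O[Si](C(C)C)(C(C)C)C(C)C)=C(OC)C(=O)O2)ccc1O[Si](C(C)C)(C(C)C)C(C)C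
F9 | step 12 | methanesulfonate of 23 | COc1cc([C@H]([C@@H](COC(C)=O)C(C=O)C(OS(C)(=O)=O)C#C[Si](C)(C)C)C2=CC(O[Si](C(C)C)(C(C)C)C(C)C)=C(OC)C(=O)O2)ccc1O[Si](C(C)C)(C(C)C)C(C)C
F0 | step 10 | none | none
A1 | alternative 1 | methyl (E)-3-[2-(3,3-dimethoxy-2-oxopropyl)-4-methoxy-5-(triisopropylsilyloxy)phenyl]prop-2-enoate | COC(=O)/C=C/c1cc(O[Si](C(C)C)(C(C)C)C(C)C)c(OC)cc1CC(=O)C(OC)OC
A2 | alternative 1 | [3-methoxy-4-(triisopropylsilyloxy)phenyl]boronic acid | COc1cc(B(O)O)ccc1O[Si](C(C)C)(C(C)C)C(C)C
A3 | alternative 1 | 1-aryl-2-methoxycarbonyl-3-hydroxy-3-(dimethoxymethyl)tetralin, aryl and ester trans, ester and hydroxyl cis | COc1cc([C@H]2c3cc(O[Si](C(C)C)(C(C)C)C(C)C)c(OC)cc3C[C@@](O)(C(OC)OC)[C@@H]2C(=O)OC)ccc1O[Si](C(C)C)(C(C)C)C(C)C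
A4 | alternative 2 | trans-3-aryl-5-(tert-butyldimethylsilyloxy)-2-[(tert-butyldimethylsilyloxy)methyl]-6-methoxyindan-1-one | COc1cc([C@H]2c3cc(O[Si](C)(C)C(C)(C)C)c(OC)cc3C(=O)[C@@H]2CO[Si](C)(C)C(C)(C)C)ccc1O[Si](C)(C)C(C)(C)C
A5 | alternative 2 | trimethylsilyldiazomethane | C[Si](C)(C)C=[N+]=[N-]
A6 | alternative 2 | trans-1-aryl-2-(silyloxymethyl)-3-oxotetralin (2-tetralone) | COc1cc([C@H]2c3cc(O[Si](C)(C)C(C)(C)C)c(OC)cc3CC(=O)[C@@H]2CO[Si](C)(C)C(C)(C)C)ccc1O[Si](C)(C)C(C)(C)C
A7 | alternative 3 | 5-(tert-butyldimethylsilyloxy)-2-[3-methoxy-4-(tert-butyldimethylsilyloxy)benzyl]-4-methoxybenzaldehyde | COc1cc(Cc2cc(O[Si](C)(C)C(C)(C)C)c(OC)cc2C=O)ccc1O[Si](C)(C)C(C)(C)C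
A8 | alternative 3 | (E)-4-acetoxybut-2-enal | CC(=O)OC/C=C/C=O
A9 | alternative 3 | 1-aryl-2-acetoxymethyl-3-formyl-4-hydroxytetralin, aryl, hydroxyl and formyl cis, acetoxymethyl trans | COc1cc([C@H]2c3cc(O[Si](C)(C)C(C)(C)C)c(OC)cc3[C@@H](O)[C@@H](C=O)[C@@H]2COC(C)=O)ccc1O[Si](C)(C)C(C)(C)C
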